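The data are simulated with made-up constants, and the scatter is random.

**Minutes of a short meeting on zeta, delta and theta**

The meeting began from slowness: I proposed that at each temperature we ask how many times slower the route to right-handed product runs than the route to left-handed product, much as one compares the time constants of two parallel channels.

in all of them: free catalyst 2.5 mol%
- Monday's: left-handed substrate 0.18 M; right-handed substrate 0.18 M; partner 1.1 equiv; impurity 1.8 mM; temperature 95 °C; run made earlier
- Friday's: left-handed substrate 0.18 M; right-handed substrate 0.18 M; partner 1.1 equiv; impurity 2.9 mM; temperature 125 °C; run made earlier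
- Tuesday's: left-handed substrate 0.36 M; right-handed substrate 0.36 M; partner 1.1 equiv; impurity 1.3 mM; temperature 95 °C; run made earlier
- zeta: left-handed substrate 0.18 M; right-handed substrate 0.18 M; partner 1.10 equiv; impurity 1.3 mM; temperature 150 °C; time 6.0 min
- delta: left-handed substrate 0.18 M; right-handed substrate 0.18 M; partner 1.10 equiv; impurity 1.3 mM; temperature 125 °C; time 6.0 min
- theta: left-handed substrate 0.18 M; right-handed substrate 0.18 M; partner 1.10 equiv; impurity 1.3 mM; temperature 100 °C; time 6.0 min

| run | time / min | left-handed product / % | right-handed product / % |
|---|---|---|---|
| Monday's | 6.00 | 4.1 | 0.9 |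
| Monday's | 12.0 | 4.9 | 2.5 |
| Monday's | 30.0 | 4.6 | 1.4 |
| Monday's | 80.0 | 5.3 | 1.4 |
| Friday's | 1.33 | 2.8 | 1.3 |
| Friday's | 3.00 | 3.1 | 0.8 |
| Friday's | 6.00 | 1.7 | 1.2 |
| Friday's | 15.0 | 2.4 | 1.0 |
| Tuesday's | 6.00 | 13.0 | 4.1 |
| Tuesday's | 12.0 | 12.4 | 3.2 |
| Tuesday's | 30.0 | 11.8 | 3.6 |
| Tuesday's | 80.0 | 12.1 | 3.7 |

(scatter of a reading: 0.5 percentage points)

- free catalyst is single-handed; left-handed substrate and right-handed substrate are mirror images of each other, charged as a racemate, each of them at the stated concentration
- an excess is the difference of the two amounts in percent of their sum
- an excess is below zero if the other one leads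

- the flask with the highest excess of left-handed product over right-handed product ("all alike" if they lie within 1.5 percentage points) (zeta / delta / theta / all alike)
- excess of left-handed product over right-handed product at the end, zeta
- excess of left-handed product over right-handed product at the end, delta
- excess of left-handed product over right-handed product at the end, theta

I argued that this slowness ratio can be read from the product amounts, since Monday's final reading holds 6.70% of the charge as product, far below the whole, so in Monday's flask the two substrates stayed close to their equal starting fractions and the ratio of the products stands close to the ratio of the rates, the selectivity factor. A colleague asked whether the stopping point matters, and I answered that Monday's ratio, summed over its readings, of 3.05 and Tuesday's of 3.38 lie close, although Tuesday's last reading shows more product, 15.8% of its charge, so we pooled them into 3.28 at 95 °C, against 2.33 from Friday's run at 125 °C.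

From these I took the temperature constant, the warming over which the slowness ratio shrinks by a factor of e, which comes to 87.3 K, though the colleague objected that Friday's right-handed readings stand near 1.0% with a scatter of 0.5 percentage points, so this constant is loose.

Carrying the ratio along it, I committed to 3.10 for theta, 2.33 for delta and 1.75 for zeta, and since the excess is the ratio less one over the ratio plus one, that makes 51.2%, 39.9% and 27.2%, with theta the highest.

The forecast, reasoning that “selectivity falls with temperature”, also named theta but stood higher than my figures, at 37% for zeta, at 45% for delta and at 53% for theta.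

The flasks gave 16.6% for zeta, 37.3% for delta and 57.0% for theta, so the highest is theta.

    partner + free catalyst + left-handed substrate → free catalyst + left-handed product (k = 3.80 M⁻² s⁻¹, Ea = 37.0 kJ mol⁻¹)
    partner + free catalyst + right-handed substrate → free catalyst + right-handed product (k = 1.00 M⁻² s⁻¹, Ea = 63.0 kJ mol⁻¹)
    free catalyst + impurity → spent catalyst A (k = 26.0 M⁻¹ s⁻¹, Ea = 46.0 kJ mol⁻¹)
    partner → decomposed reagent (k = 7.60 × 10⁻⁴ s⁻¹, Ea = 112 kJ mol⁻¹)
    partner + free catalyst → spent catalyst B (k = 0.110 M⁻¹ s⁻¹, Ea = 49.0 kJ mol⁻¹)
    (constants at 100 °C)

Delta's product ratio of 2.19 and zeta's of 1.40 put the temperature constant at 55.6 K, shorter than the 87.3 K read from the earlier runs, and zeta is where my figure stood furthest off. The neighbouring flask is delta repeated at 100 °C: carrying delta's ratio down by this shorter constant gives 3.44, an excess of 55.0%, and that flask gave 57.0%, with 5.25% of the charge as left-handed product.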